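The route rests on opening ring B (C5–C10) at the C8–C9 bond. It exploits two features. C8 (bearing C17) and quaternary C9 (bearing C20 and C11) are neighbours in ring B, and C11 can be carried at the carboxylic acid oxidation level. An Ireland–Claisen ring contraction forms C8–C9, closes ring B, sets both stereocentres from the C6 carbinol and releases C11 as an acid, all in one operation. Its precursor is a δ-lactone fused to ring A (C1–C5, C10; the C1=C10 alkene and the C4 ester are already in place). In it C11 is the carbonyl, the ring oxygen sits on C6, and C6 carries a (Z)-propenyl group.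

Key step: step 8

Remark on the chemistry: halimane numbering is used; the target reads as (4S,5R,8R,9S,13S); the C9 stereocentre of the coupling product and of both lactones is erased in the key step, so its epimers are carried together and the lactones are drawn as the 9R epimer.

Step 1
Reactants: 1 but-2-yn-1-ol
Product: 2 but-2-ynal
Conditions: MnO2 (activated, excess), CH2Cl2, rt; filter, dry over 4 Å sieves, use as solution
Reagents that add atoms: none
Why: Heterogeneous MnO2 oxidation is selective for propargylic alcohols and stops at the volatile ynal, which is used without concentration.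

Step 2
Reactants: 3 methyl 3-oxocyclohex-1-ene-1-carboxylate; 2 but-2-ynal
Product: 5 anti ketol methyl (1S,2R)-2-[(1S)-1-hydroxybut-2-yn-1-yl]-1-methyl-3-oxocyclohexane-1-carboxylate, via methylzinc enolate 4 (not isolated)
Conditions: Me2Zn, (CuOTf)2·C6H6 (2.5 mol %), chiral aryloxide-tethered imidazolin-2-ylidene ligand (5 mol %, from its imidazolinium salt and Ag2O; antipode that attacks the Re face of C4), t-BuOMe, −30 °C; then 2 in CH2Cl2, −78 °C; cold aq NH4Cl
Reagents that add atoms: dimethylzinc, C[Zn]C
Why: Copper-catalysed asymmetric conjugate addition puts methyl on the Re face of C4 (beta to the ketone, the stronger acceptor) and fixes the quaternary centre under ligand control, and the regiodefined enolate 4 then undergoes a tandem aldol through a Zimmerman–Traxler chair, where the ring-locked (E)-enolate should give the anti C5/C6 pair and approach anti to the pseudoaxial C19 methyl should place C6 cis to the ester, minor diastereomers being removed by chromatography.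

Step 3
Reactants: 5 anti ketol
Product: 6 C6 triethylsilyl ether of 5 (4S,5R,6S)
Conditions: Et3SiOTf, 2,6-lutidine, CH2Cl2, −78 °C
Reagents that add atoms: triethylsilyl trifluoromethanesulfonate, CC[Si](CC)(CC)OS(=O)(=O)C(F)(F)F
Why: Silyl ether formation under non-basic conditions blocks retro-aldol cleavage and also blocks attack of the C6 oxygen on the cis C18 methyl ester (gamma-lactone formation), which would consume the oxygen needed for the delta-lactone.

Step 4
Reactants: 6 silyl ether ketone
Product: 7 C1=C10 enol triflate of 6 (4S,5R,6S)
Conditions: KN(SiMe3)2, THF, −78 °C; then PhNTf2, −78 to 0 °C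
Reagents that add atoms: N-phenylbis(trifluoromethanesulfonimide), O=S(=O)(N(c1ccccc1)S(=O)(=O)C(F)(F)F)C(F)(F)F
Why: Kinetic enolisation should occur only at the C1 methylene because C5–H is buried between quaternary C4 and the silyloxy side chain, and O-sulfonylation gives the enol triflate without touching C5 or eliminating the beta-silyloxy group (enol triflate formation).

Step 5
Reactants: 7 enol triflate; 8 tert-butyl 2-bromopropanoate (racemic)
Product: 10 diester in which the triflate of 7 is replaced by a 1-(tert-butoxycarbonyl)ethyl group comprising C9 C20 C11 (4S,5R,6S; C9 epimers), via Reformatsky reagent 9 (not isolated)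
Conditions: 8, Zn dust (Me3SiCl-activated), THF, 40 °C; then 7, Pd(PPh3)4 (5 mol %), THF, 60 °C
Reagents that add atoms: none
Why: Negishi-type coupling of a Reformatsky reagent (oxidative addition of zerovalent palladium to the C10–O bond, transmetalation, reductive elimination) forms C9–C10 under neutral conditions that spare the beta,gamma-alkene, alkyne, silyl ether and C5, and the tert-butyl ester keeps C11 distinguishable from the C18 methyl ester.

Step 6
Reactants: 10 diester
Product: 12 alkynyl delta-lactone with O on C6 and C11 as carbonyl and prop-1-ynyl on C6 (4S,5R,6S; 9R drawn), via hydroxy acid 11 (not isolated)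
Conditions: CF3CO2H–CH2Cl2 (1:4), 0 °C to rt, evaporate; then EDC·HCl, DMAP, CH2Cl2 (0.01 M), 0 °C to rt
Reagents that add atoms: none
Why: Acidolysis removes the tert-butyl ester and silyl ether while C6 is still an acid-stable propargylic centre, and carbodiimide activation (Steglich-type lactonisation) makes C11 far more electrophilic than the neopentyl C18 methyl ester, so the C6 hydroxyl should close the delta-lactone with retention rather than the gamma-lactone.

Step 7
Reactants: 12 alkynyl delta-lactone
Product: 13 (Z)-propenyl delta-lactone, the rearrangement precursor (4S,5R,6R; 9R drawn)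
Conditions: H2 (1 atm), Pd/CaCO3 poisoned with Pb(OAc)2, quinoline, EtOAc, rt, stopped after 1 equiv H2
Reagents that add atoms: none
Why: Lindlar semihydrogenation delivers hydrogen syn to the internal alkyne to give the (Z)-alkene, while the hindered trisubstituted C1=C10 alkene and the allylic C–O bond are left alone by the poisoned catalyst.

Step 8
Reactants: 13 (Z)-propenyl delta-lactone
Product: 16 bicyclic C11 acid with C1=C10 and C6=C7 alkenes (4S,5R,8R,9S), via silyl ketene acetal 14 (not isolated), via silyl ester 15 (not isolated)
Conditions: LiN(SiMe3)2, t-BuMe2SiCl, THF–DMPU, −78 to 0 °C; pentane extraction, solvent change; toluene, 110 °C; then aq HF, MeCN, 0 °C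
Reagents that add atoms: none
Why: Deprotonation at C9, the only acidic C–H (alpha to the lactone carbonyl and allylic to C1=C10; the C4 ester has no alpha hydrogen), and O-silylation give the ring-locked dienyl ketene acetal 14, whose C9=C11–O–C6–C7=C8 array undergoes a concerted suprafacial [3,3] shift that makes C8–C9, breaks C6–O, moves the alkene to C6=C7 and frees C11 as silyl ester 15. The closest known reaction type is the Ireland–Claisen ring contraction of 6-alkenyl delta-lactones and 6-alkenyl dioxanones to cyclohexene or dihydropyran carboxylic acids. Ring B (C5–C10) closes in the lactone-to-carbocycle mode: the C5–C10 bond ties C6 to C9, so only a boat-like, bicyclo[2.2.2]octane-shaped transition state can be reached and the new ring alkene is necessarily cis. C9 is set by C6, because the propenyl arm lies on the lactone face that carries H5, so C8 bonds to that face of C9, C11 is pushed to the opposite face and C20 ends cis to H5. C8 is set by alkene geometry, because in the boat the (Z)-methyl takes the inside position beside the C5–C10 bridge (facing only sp2 C10 and H5) and ends cis to C20 and trans to C11. The step needs C9 rather than C1 reactivity of the extended ketene acetal and retention of Z geometry; the first is enforced because the heteroannular diene is locked s-trans and C1 cannot reach C8, the second because neither acid nor metal is present during heating.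

Step 9
Reactants: 16 bicyclic C11 acid
Product: 18 C11 aldehyde (4S,5R,8R,9S), via acid chloride 17 (not isolated)
Conditions: 1-chloro-N,N,2-trimethylprop-1-en-1-amine, CH2Cl2, 0 °C; then LiAlH(Ot-Bu)3, THF, −78 °C
Reagents that add atoms: none
Why: Neutral chlorination followed by partial reduction of the acid chloride with the bulky hydride stops at the non-enolisable neopentyl aldehyde, leaves the C18 methyl ester alone and avoids borane, which would hydroborate C6=C7.

Step 10
Reactants: 19 (R)-4-methoxy-2-methyl-4-oxobutanoic acid
Product: 20 methyl (R)-4-hydroxy-3-methylbutanoate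
Conditions: BH3·SMe2, THF, 0 °C to rt; MeOH quench; used crude
Reagents that add atoms: none
Why: Chemoselective borane reduction of the free acid in the presence of the ester differentiates the future C12 and C15 termini, and the untouched (R)-centre becomes 13S in the target only because the ranking of C12 and C14 switches.

Step 11
Reactants: 20 hydroxy ester
Product: 21 methyl (R)-3-methyl-4-[(1-phenyl-1H-tetrazol-5-yl)sulfanyl]butanoate
Conditions: 1-phenyl-1H-tetrazole-5-thiol, PPh3, DIAD, THF, 0 °C to rt
Reagents that add atoms: 1-phenyl-1H-tetrazole-5-thiol, Sc1nnnn1-c1ccccc1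
Why: Mitsunobu thioetherification of the primary alcohol is fast and neutral, so it consumes the hydroxy ester before it can lactonise and does not involve the stereocentre.

Step 12
Reactants: 21 sulfide ester
Product: 22 (R)-3-methyl-4-[(1-phenyl-1H-tetrazol-5-yl)sulfanyl]butan-1-ol
Conditions: i-Bu2AlH, CH2Cl2, −78 to 0 °C; aq KNaC4H4O6
Reagents that add atoms: none
Why: Ester reduction with the aluminium hydride is carried out at the sulfide stage, where the tetrazolyl group is inert to hydride.

Step 13
Reactants: 22 sulfide alcohol
Product: 23 tert-butyldimethylsilyl ether of 22 (R)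
Conditions: t-BuMe2SiCl, imidazole, CH2Cl2, rt
Reagents that add atoms: tert-butyldimethylsilyl chloride, CC(C)(C)[Si](C)(C)Cl
Why: Silyl protection of the C15 hydroxyl removes the only acidic proton and prevents intramolecular attack on the tetrazole during the later olefination.

Step 14
Reactants: 23 silyl ether sulfide
Product: 24 (R)-5-{[4-(tert-butyldimethylsilyloxy)-2-methylbutyl]sulfonyl}-1-phenyl-1H-tetrazole
Conditions: 30% aq H2O2, (NH4)6Mo7O24·4H2O (10 mol %), EtOH, 0 °C to rt
Reagents that add atoms: hydrogen peroxide, OO
Why: Molybdate-catalysed peroxide oxidation takes the sulfide to the sulfone under conditions that a primary silyl ether tolerates.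

Step 15
Reactants: 18 C11 aldehyde; 24 C12–C15 sulfone
Product: 25 triene silyl ether with a new C11=C12 alkene (E drawn; geometry irrelevant; 4S,5R,8R,9S,13R)
Conditions: 24, KN(SiMe3)2, DME, −60 °C; then 18, −60 °C to rt
Reagents that add atoms: none
Why: Julia–Kocienski olefination (addition, Smiles rearrangement, loss of SO2 and tetrazolone) joins C11 to C12 on a non-enolisable aldehyde, and neither C9 nor C13 carries an acidic hydrogen.

Step 16
Reactants: 25 triene silyl ether
Product: 26 silyl ether with saturated C6–C7 and C11–C12 and retained C1=C10 (4S,5R,8R,9S,13S)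
Conditions: TsNHNH2 (excess, in portions), NaOAc, DME–H2O, reflux
Reagents that add atoms: none
Why: Diimide reduction transfers H2 in a concerted way at a rate that falls steeply with substitution, so both disubstituted alkenes should be saturated while the trisubstituted C1=C10 alkene next to quaternary C9 survives, and no metal hydride is present to move it.

Step 17
Reactants: 26 silyl ether
Product: 27 C15 alcohol (4S,5R,8R,9S,13S)
Conditions: HF·pyridine, THF, 0 °C to rt
Reagents that add atoms: none
Why: Fluoride-driven desilylation of the primary silyl ether is mild enough for the methyl ester and the ring alkene.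

Step 18
Reactants: 27 C15 alcohol
Product: 28 target CNP0151222.1, methyl 15-acetoxyhalim-1(10)-en-18-oate (4S,5R,8R,9S,13S)
Conditions: Ac2O, pyridine, DMAP (cat.), CH2Cl2, rt
Reagents that add atoms: acetic anhydride, CC(=O)OC(C)=O
Why: DMAP-catalysed acetylation of the unhindered primary alcohol completes the target without affecting any stereocentre.

Compound list
1 | but-2-yn-1-ol | CC#CCO | starting material
2 | but-2-ynal | CC#CC=O | intermediate
3 | methyl 3-oxocyclohex-1-ene-1-carboxylate | COC(=O)C1=CC(=O)CCC1 | starting material
4 | methylzinc C5=C10 enolate of methyl (S)-1-methyl-3-oxocyclohexane-1-carboxylate | COC(=O)[C@@]1(C)CCCC(O[Zn]C)=C1 | intermediate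
5 | methyl (1S,2R)-2-[(1S)-1-hydroxybut-2-yn-1-yl]-1-methyl-3-oxocyclohexane-1-carboxylate | COC(=O)[C@@]1(C)CCCC(=O)[C@H]1[C@H](O)C#CC | intermediate
6 | C6 triethylsilyl ether of 5 | COC(=O)[C@@]1(C)CCCC(=O)[C@H]1[C@H](O[Si](CC)(CC)CC)C#CC | intermediate
7 | C1=C10 enol triflate of 6 | COC(=O)[C@@]1(C)CCC=C(OS(=O)(=O)C(F)(F)F)[C@H]1[C@H](O[Si](CC)(CC)CC)C#CC | intermediate
8 | tert-butyl 2-bromopropanoate (racemic) | CC(Br)C(=O)OC(C)(C)C | starting material
9 | bromozinc Reformatsky reagent of 8 | CC([Zn]Br)C(=O)OC(C)(C)C | intermediate
10 | C10-coupled methyl/tert-butyl diester (C9 epimers) | COC(=O)[C@@]1(C)CCC=C(C(C)C(=O)OC(C)(C)C)[C@H]1[C@H](O[Si](CC)(CC)CC)C#CC | intermediate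
11 | C6 hydroxy C11 acid (C9 epimers) | COC(=O)[C@@]1(C)CCC=C(C(C)C(=O)O)[C@H]1[C@H](O)C#CC | intermediate
12 | alkynyl delta-lactone (9R drawn) | COC(=O)[C@@]1(C)CCC=C2[C@H]1[C@@H](C#CC)OC(=O)[C@@H]2C | intermediate
13 | (Z)-propenyl delta-lactone, key-step precursor (9R drawn) | COC(=O)[C@@]1(C)CCC=C2[C@H]1[C@@H](/C=C\C)OC(=O)[C@@H]2C | intermediate
14 | tert-butyldimethylsilyl ketene acetal of 13 | COC(=O)[C@@]1(C)CCC=C2[C@H]1[C@@H](/C=C\C)OC(O[Si](C)(C)C(C)(C)C)=C2C | intermediate
15 | tert-butyldimethylsilyl ester of 16 | COC(=O)[C@@]1(C)CCC=C2[C@H]1C=C[C@@H](C)[C@]2(C)C(=O)O[Si](C)(C)C(C)(C)C | intermediate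
16 | bicyclic C11 acid, key-step product | COC(=O)[C@@]1(C)CCC=C2[C@H]1C=C[C@@H](C)[C@]2(C)C(=O)O | intermediate
17 | C11 acid chloride | COC(=O)[C@@]1(C)CCC=C2[C@H]1C=C[C@@H](C)[C@]2(C)C(=O)Cl | intermediate
18 | C11 aldehyde | COC(=O)[C@@]1(C)CCC=C2[C@H]1C=C[C@@H](C)[C@]2(C)C=O | intermediate
19 | (R)-4-methoxy-2-methyl-4-oxobutanoic acid | OC(=O)[C@H](C)CC(=O)OC | starting material
20 | methyl (R)-4-hydroxy-3-methylbutanoate | OC[C@H](C)CC(=O)OC | intermediate
21 | methyl (R)-3-methyl-4-[(1-phenyl-1H-tetrazol-5-yl)sulfanyl]butanoate | c1ccccc1-n1nnnc1SC[C@H](C)CC(=O)OC | intermediate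
22 | (R)-3-methyl-4-[(1-phenyl-1H-tetrazol-5-yl)sulfanyl]butan-1-ol | c1ccccc1-n1nnnc1SC[C@H](C)CCO | intermediate
23 | tert-butyldimethylsilyl ether of 22 | c1ccccc1-n1nnnc1SC[C@H](C)CCO[Si](C)(C)C(C)(C)C | intermediate
24 | C12–C15 phenyltetrazolyl sulfone (R) | c1ccccc1-n1nnnc1S(=O)(=O)C[C@H](C)CCO[Si](C)(C)C(C)(C)C | intermediate
25 | triene silyl ether (C11=C12 E drawn) | COC(=O)[C@@]1(C)CCC=C2[C@H]1C=C[C@@H](C)[C@]2(C)/C=C/[C@H](C)CCO[Si](C)(C)C(C)(C)C | intermediate
26 | 15-silyloxy halim-1(10)-en-18-oate | COC(=O)[C@@]1(C)CCC=C2[C@H]1CC[C@@H](C)[C@]2(C)CC[C@H](C)CCO[Si](C)(C)C(C)(C)C | intermediate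
27 | methyl 15-hydroxyhalim-1(10)-en-18-oate | COC(=O)[C@@]1(C)CCC=C2[C@H]1CC[C@@H](C)[C@]2(C)CC[C@H](C)CCO | intermediate
28 | methyl 15-acetoxyhalim-1(10)-en-18-oate (CNP0151222.1) | COC(=O)[C@@]1(C)CCC=C2[C@H]1CC[C@@H](C)[C@]2(C)CC[C@H](C)CCOC(C)=O | target

Total step count: 18. Longest linear sequence: 13 (steps 1–9 and 15–18); steps 10–14 form the convergent side branch.

Steps most likely to fail

Risk 1, step 8. In the boat both the C5 bridge carbon and the (Z)-methyl sit on the inside of the allyl unit. The resulting A(1,3)-type strain may slow the [3,3] shift so much that desilylation or fragmentation of the ketene acetal overtakes it. The fallback sets out from 13 and comes back at 18. It moves the rearrangement to the more heat-resistant enol ether level. One equivalent of i-Bu2AlH at −78 °C should reduce the lactone carbonyl, but not the neopentyl C18 ester, to the lactol F1. MsCl and Et3N should then eliminate across C9–C11 to give the cyclic dienol ether F2. Heating F2 in a base-washed sealed tube (toluene, 180–200 °C) should trigger the aliphatic Claisen ring contraction known for 2-alkenyl-3,4-dihydro-2H-pyrans. This passes through the same boat, with the same relay from C6 and the (Z)-alkene, and delivers aldehyde 18 directly, so step 9 is no longer needed.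

Risk 2, step 2. The C19 methyl and the C18 ester differ little in size, so facial selectivity at C5 may be poor, and anti selectivity at C6 may erode with the slim ynal. The fallback sets out from 3 and comes back at 7. It builds the quaternary centre last.
- Ligated copper hydride (Cu(OAc)2·H2O, the DTBM-SEGPHOS antipode that gives 4R, (EtO)2MeSiH, toluene, −30 °C) performs an asymmetric 1,4-hydrosilylation to the silyl enol ether F3.
- A Mukaiyama aldol with 2 (BF3·OEt2, −78 °C) now meets a single C4 substituent and should add anti to it, giving the trans ketol F4.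
- Silylation as in step 3 gives the silyl ether F5, and triflation as in step 4 gives the enol triflate F6.
- LiN(i-Pr)2 and then MeI methylate the exocyclic C4 ester enolate anti to the pseudoaxial C5 side chain. This places C19 trans and C18 cis to C6 and gives 7.

Risk 3, step 5. Transmetalation and reductive elimination at C10, which is crowded by the C5 side chain, may be slow. Protonation of the zinc enolate or reduction of the triflate could then compete. The fallback sets out from 7 and comes back at 10. It reverses the polarity of the coupling. Borylation of 7 (bis(pinacolato)diboron, PdCl2(dppf), KOPh, dioxane) should give the alkenyl boronate F7. F7 is then joined to the electrophilic alpha-bromo ester 8 in a nickel-catalysed Suzuki-type coupling of alpha-halo carbonyl compounds (Ni(PPh3)4, K3PO4, toluene, 80 °C), again without strong base.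

Further compounds
F1 | step 8 | C11 lactol of 13 (anomers) | COC(=O)[C@@]1(C)CCC=C2[C@H]1[C@@H](/C=C\C)OC(O)[C@@H]2C
F2 | step 8 | cyclic dienol ether with C9=C11 and C1=C10 | COC(=O)[C@@]1(C)CCC=C2[C@H]1[C@@H](/C=C\C)OC=C2C
F3 | step 2 | diethoxy(methyl)silyl enol ether of methyl (R)-3-oxocyclohexane-1-carboxylate | COC(=O)[C@@H]1CCCC(O[Si](C)(OCC)OCC)=C1
F4 | step 2 | methyl (1R,2R)-2-[(1S)-1-hydroxybut-2-yn-1-yl]-3-oxocyclohexane-1-carboxylate | COC(=O)[C@@H]1CCCC(=O)[C@H]1[C@H](O)C#CC
F5 | step 2 | C6 triethylsilyl ether of F4 | COC(=O)[C@@H]1CCCC(=O)[C@H]1[C@H](O[Si](CC)(CC)CC)C#CC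
F6 | step 2 | C1=C10 enol triflate of F5 | COC(=O)[C@@H]1CCC=C(OS(=O)(=O)C(F)(F)F)[C@H]1[C@H](O[Si](CC)(CC)CC)C#CC
F7 | step 5 | C10 pinacol boronate corresponding to 7 | COC(=O)[C@@]1(C)CCC=C(B2OC(C)(C)C(C)(C)O2)[C@H]1[C@H](O[Si](CC)(CC)CC)C#CC
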